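The data stem from a simulated flask from invented constants; the scatter is artificial.

Sunday's flask, at its last reading, still held 4.3% of G and 6.6% of X, and the rest of the charge went unread.

| setting | Sunday's | flask |
|---|---|---|
| G | 0.28 M | 0.28 M |
| Z | 150 mM (held) | 150 mM (held) |
| remark | the very flask that is asked about, followed so far |  |
| time |  | 2.0 h |

Sunday's run (percent of the G charged)

| time / min | G / % | X / % |
|---|---|---|
| 2.00 | 69.9 | 22.3 |
| 3.00 | 57.9 | 27.0 |
| 4.00 | 46.8 | 27.2 |
| 6.00 | 32.1 | 26.4 |
| 10.0 | 16.3 | 16.6 |
| 15.0 | 8.0 | 10.6 |
| 25.0 | 4.3 | 6.6 |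

(readings scatter by 0.5 percentage points)

- what was read earlier has a scatter of 0.5 percentage points, one standard deviation
- at the start none of Z is in solution

- how much of the G has reacted by 2.0 h
- how much X there is at 2.0 h, in percent of the G charged

At 25.0 min the part of the charge that is neither G nor X read 13.5 times X. This multiple is the remainder ratio ρ, and at 15.0 min it read 7.68. The dispute over this flask is whether ρ stops rising.

One side extends the first-order decay. The last two readings give rate constants of 0.0621 min⁻¹ for G and 0.0474 min⁻¹ for X. Over the remaining 95.0 min these leave 0.0118% of G and 0.0732% of X, so ρ reaches 1365.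

The other side answers that G's constant has already sunk from 0.188 min⁻¹ in the early readings, so the decline is dying out. This is the forecast: 97% reacted and 4.5% of X, since “G should level near 3%, and X near 4.5% (X/G about 1.5)”. Its numbers put ρ at 20.6.

The flask gives 97.5% reacted and 5.60% of X at 2.0 h, so the plateau side wins. The flask's ρ, reckoned the same way, stops at 16.4, above the 13.5 read on Sunday at 25.0 min, and X is still 5.60% at 20.0 h. The decay side has its region before 0.266 h, where the reacted share still lies over 5 points below its value at 2.0 h.

    X ⇌ E (K = 16.4, k = 0.00584 s⁻¹)
    G + L ⇌ X + D (K = 5.10, k = 0.0361 M⁻¹ s⁻¹)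
    Z ⇌ L, rate k3*(csat - [L]) (kL = 0.0338 s⁻¹)
    L → Q (k = 0.00900 s⁻¹)

The remainder of this flask at 2.0 h is E, 91.9%, and its ρ agrees with the constant K of X ⇌ E, 16.4, which is thermodynamic rather than kinetic control of X against E; the relaxation half-life of that pair by this step alone, both ways together, is 1.86 min, short against 2.0 h. The neighbouring flask is charged with 1.1 M of G, with the time and all else held. Its reacted share of 91.3%, divided by one plus ρ, gives 5.25% of X. That neighbouring flask shows 5.25% of X, with 86.0% of E and 8.72% of G remaining.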